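**Plan**
- Retrosynthesis, late cuts: the O–CH3 bond of the ortho ether and the aryl CO–OCH3 bond are protecting-group cleavages; the ketone C(=O)–C11 bond is cut to a Weinreb amide and an undecyl Grignard reagent.
- Key cut: both ring–carbon bonds, C6–CH2 and C1–CO2, are removed together, which leads back to dimethyl malonate and 3,5-dimethoxybenzyne.
- Enabling feature: numbering the arene from the carboxyl carbon (C1) through the phenol carbon (C2) and the methoxy carbon (C4) to the carbon bearing the ketone chain (C6), the carboxyl and the CH2 sit on adjacent carbons next to the C2 oxygen. These are the two ends of an aryne triple bond flanked by a methoxy group, and that methoxy group also fixes the direction of addition.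
- Forward order: 3,5-dimethoxyphenol is converted into the ortho-silyl aryl triflate (steps 1–3). Aryne insertion into malonate gives the homophthalate (step 4). The aliphatic ester is taken to the C13 ketone via the acid, the Weinreb amide and undecylmagnesium bromide (steps 5–8). Ortho-demethylation and ester hydrolysis finish the route (steps 9–10).
- No ring is formed and the target has no stereocentre. Control is needed only over regiochemistry (bromination, aryne addition, demethylation) and over the distinction between the two esters.

Key step: step 4

Remark: the target is taken as the open-chain keto acid (not its lactol or isocoumarin form), so the final acidification is done cold; salts that are merely protonated on work-up are not numbered separately from their neutral forms.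

**Route**

Step 1
Reactants: 1 3,5-dimethoxyphenol
Product: 2 2-bromo-3,5-dimethoxyphenol
Conditions: NBS (1.0 equiv), CH2Cl2, −78 °C to rt; chromatography
Reagents that add atoms: N-bromosuccinimide, O=C1CCC(=O)N1Br
Why: Electrophilic aromatic bromination of a phenol, in which the two equivalent carbons ortho to the hydroxyl (each also para to a methoxy group) should be favoured over the more crowded carbon between the two methoxy groups by statistics, sterics and hydrogen bonding of the phenol to NBS, and any para isomer is removed by chromatography.

Step 2
Reactants: 2 2-bromo-3,5-dimethoxyphenol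
Product: 3 (2-bromo-3,5-dimethoxyphenoxy)trimethylsilane
Conditions: (Me3Si)2NH, THF, 70 °C; evaporate
Reagents that add atoms: hexamethyldisilazane, C[Si](C)(C)N[Si](C)(C)C
Why: Silylation of the phenol by the silazane, driven by loss of ammonia, gives the aryl silyl ether salt-free so that it can be carried on after evaporation.

Step 3
Reactants: 3 (2-bromo-3,5-dimethoxyphenoxy)trimethylsilane
Product: 6 3,5-dimethoxy-2-(trimethylsilyl)phenyl trifluoromethanesulfonate, via aryllithium 4 (not isolated), via lithium phenolate 5 (not isolated)
Conditions: n-BuLi, THF, −100 to −80 °C; then Tf2O, −100 to −80 °C; aq. NaHCO3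
Reagents that add atoms: trifluoromethanesulfonic anhydride, O=S(=O)(OS(=O)(=O)C(F)(F)F)C(F)(F)F; n-butyllithium, [Li]CCCC (lithium of 4 and 5 only)
Why: Bromine–lithium exchange gives aryllithium 4, whose anionic 1,3 O-to-C silyl shift (retro-Brook rearrangement) places silicon on the carbon that carried bromine and leaves phenolate 5, which is O-sulfonylated by Tf2O at low temperature.

Step 4
Reactants: 6 3,5-dimethoxy-2-(trimethylsilyl)phenyl trifluoromethanesulfonate; 7 dimethyl malonate
Product: 9 methyl 2,4-dimethoxy-6-(2-methoxy-2-oxoethyl)benzoate, via 3,5-dimethoxybenzyne 8 (not isolated)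
Conditions: KF, 18-crown-6, THF, 0 °C to rt; 6 added slowly to a slight excess of 7
Reagents that add atoms: none
Why: Fluoride attack on silicon expels triflate and releases aryne 8, the malonate enolate adds to the aryne carbon remote from the flanking methoxy group, the aryl anion thus placed ortho to that methoxy group attacks one ester carbonyl of the malonate unit, and the strained benzocyclobutenoxide fragments to the benzylic ester enolate, which is protonated to 9. The closest known reaction type is the fluoride-triggered insertion of arynes into the C–C sigma bond of malonates and beta-keto esters (aryne acyl-alkylation). No ring remains in the product: the only closure is the transient 4-exo-trig addition of the aryl anion to the ester carbonyl, and it is undone at once by ring opening. No stereocentre is formed. The step needs a single regiochemistry of addition to the unsymmetrical aryne, and the methoxy group next to the triple bond secures it, because its inductive pull makes the distal aryne carbon the electrophilic one and stabilises negative charge on the proximal carbon, so the CH2CO2Me arm ends up meta and the migrating CO2Me group ortho to that oxygen. Slow addition of 6 in a crown-ether-activated aprotic medium should hold back both premature protonation of the aryl anion and a second arylation at the benzylic CH2 of 9.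

Step 5
Reactants: 9 methyl 2,4-dimethoxy-6-(2-methoxy-2-oxoethyl)benzoate
Product: 10 2-[3,5-dimethoxy-2-(methoxycarbonyl)phenyl]acetic acid
Conditions: LiOH·H2O (1.1 equiv), THF/H2O, 0 °C to rt; then dilute aq. HCl
Reagents that add atoms: lithium hydroxide, [Li+].[OH-]
Why: Chemoselective saponification, since hydroxide attacks the unhindered arylacetic ester far faster than the benzoate, which is flanked by two ortho substituents and deactivated by two donor methoxy groups.

Step 6
Reactants: 10 2-[3,5-dimethoxy-2-(methoxycarbonyl)phenyl]acetic acid
Product: 12 methyl 2,4-dimethoxy-6-{2-[methoxy(methyl)amino]-2-oxoethyl}benzoate, via acyl imidazolide 11 (not isolated)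
Conditions: 1,1'-carbonyldiimidazole, CH2Cl2, rt; then MeNHOMe·HCl, rt
Reagents that add atoms: N,O-dimethylhydroxylamine hydrochloride, CNOC.Cl; 1,1'-carbonyldiimidazole, O=C(n1ccnc1)n1ccnc1 (imidazolyl group of 11 only)
Why: Carboxyl activation as acyl imidazolide 11 followed by acyl substitution with N,O-dimethylhydroxylamine is a standard Weinreb amide synthesis that needs no strong base and leaves the hindered benzoate untouched.

Step 7
Reactants: 13 1-bromoundecane
Product: 14 undecylmagnesium bromide (titrated THF solution)
Conditions: Mg turnings, iodine crystal, THF, 40 °C to reflux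
Reagents that add atoms: magnesium, [Mg]
Why: Insertion of magnesium metal into a primary C–Br bond (Grignard reagent formation) is routine, and slow addition of the bromide limits Wurtz coupling.

Step 8
Reactants: 12 methyl 2,4-dimethoxy-6-{2-[methoxy(methyl)amino]-2-oxoethyl}benzoate; 14 undecylmagnesium bromide
Product: 16 methyl 2,4-dimethoxy-6-(2-oxotridecyl)benzoate, via magnesium hemiaminal chelate 15 (not isolated)
Conditions: 14 (1.5 equiv), THF, −20 to 0 °C; then dilute aq. HCl, 0 °C
Reagents that add atoms: none
Why: Weinreb ketone synthesis, in which the Grignard reagent adds once to give the magnesium-chelated tetrahedral adduct 15 that persists until acidic work-up and so cannot over-add, while the doubly ortho-substituted benzoate is left alone and the low temperature limits deprotonation of the benzylic CH2.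

Step 9
Reactants: 16 methyl 2,4-dimethoxy-6-(2-oxotridecyl)benzoate
Product: 18 methyl 2-hydroxy-4-methoxy-6-(2-oxotridecyl)benzoate, via aryloxydichloroborane 17 (not isolated)
Conditions: BCl3 (2.5 equiv), CH2Cl2, −78 to 0 °C; then H2O
Reagents that add atoms: boron trichloride, ClB(Cl)Cl (boron and chlorine of 17 only)
Why: BCl3 binds the ester carbonyl and the neighbouring methoxy oxygen in a six-membered chelate, so chloride removes only that methyl group (chelation-controlled Lewis-acid cleavage of an aryl methyl ether) to give 17, hydrolysed on work-up, while the unchelated 4-methoxy group, the methyl ester and the ketone should survive at or below 0 °C.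

Step 10
Reactants: 18 methyl 2-hydroxy-4-methoxy-6-(2-oxotridecyl)benzoate
Product: 19 2-hydroxy-4-methoxy-6-(2-oxotridecyl)benzoic acid
Conditions: KOH (excess), EtOH/H2O, 70 °C; then dilute aq. HCl, 0 °C
Reagents that add atoms: potassium hydroxide, [K+].[OH-]
Why: Saponification of the hindered salicylate ester with excess aqueous hydroxide, which the neighbouring ketone enolate can assist through a transient enol lactone that hydroxide reopens, gives the phenoxide–carboxylate dianion, and cold acidification should release 19 without lactonisation or loss of CO2.

**Compound list**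

1 | 3,5-dimethoxyphenol | COc1cc(O)cc(OC)c1 | starting material
2 | 2-bromo-3,5-dimethoxyphenol | COc1cc(O)c(Br)c(OC)c1 | intermediate
3 | (2-bromo-3,5-dimethoxyphenoxy)trimethylsilane | COc1cc(O[Si](C)(C)C)c(Br)c(OC)c1 | intermediate
4 | [2,4-dimethoxy-6-(trimethylsilyloxy)phenyl]lithium, not isolated | COc1cc(O[Si](C)(C)C)c([Li])c(OC)c1 | intermediate
5 | lithium 3,5-dimethoxy-2-(trimethylsilyl)phenolate, not isolated | [Li+].[O-]c1cc(OC)cc(OC)c1[Si](C)(C)C | intermediate
6 | 3,5-dimethoxy-2-(trimethylsilyl)phenyl trifluoromethanesulfonate | COc1cc(OC)c([Si](C)(C)C)c(OS(=O)(=O)C(F)(F)F)c1 | intermediate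
7 | dimethyl malonate | COC(=O)CC(=O)OC | starting material
8 | 3,5-dimethoxybenzyne (1,2-didehydro-3,5-dimethoxybenzene), not isolated | COC1=CC(OC)=CC#C1 | intermediate
9 | methyl 2,4-dimethoxy-6-(2-methoxy-2-oxoethyl)benzoate | COC(=O)Cc1cc(OC)cc(OC)c1C(=O)OC | intermediate
10 | 2-[3,5-dimethoxy-2-(methoxycarbonyl)phenyl]acetic acid | OC(=O)Cc1cc(OC)cc(OC)c1C(=O)OC | intermediate
11 | methyl 2-[2-(1H-imidazol-1-yl)-2-oxoethyl]-4,6-dimethoxybenzoate, not isolated | COC(=O)c1c(CC(=O)n2ccnc2)cc(OC)cc1OC | intermediate
12 | methyl 2,4-dimethoxy-6-{2-[methoxy(methyl)amino]-2-oxoethyl}benzoate | CON(C)C(=O)Cc1cc(OC)cc(OC)c1C(=O)OC | intermediate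
13 | 1-bromoundecane | CCCCCCCCCCCBr | starting material
14 | undecylmagnesium bromide | CCCCCCCCCCC[Mg]Br | intermediate
15 | methyl 2-{2-[(bromomagnesio)oxy]-2-[methoxy(methyl)amino]tridecyl}-4,6-dimethoxybenzoate, not isolated | CCCCCCCCCCCC(O[Mg]Br)(Cc1cc(OC)cc(OC)c1C(=O)OC)N(C)OC | intermediate
16 | methyl 2,4-dimethoxy-6-(2-oxotridecyl)benzoate | CCCCCCCCCCCC(=O)Cc1cc(OC)cc(OC)c1C(=O)OC | intermediate
17 | methyl 2-[(dichloroboranyl)oxy]-4-methoxy-6-(2-oxotridecyl)benzoate, not isolated | CCCCCCCCCCCC(=O)Cc1cc(OC)cc(OB(Cl)Cl)c1C(=O)OC | intermediate
18 | methyl 2-hydroxy-4-methoxy-6-(2-oxotridecyl)benzoate | CCCCCCCCCCCC(=O)Cc1cc(OC)cc(O)c1C(=O)OC | intermediate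
19 | 2-hydroxy-4-methoxy-6-(2-oxotridecyl)benzoic acid | CCCCCCCCCCCC(=O)Cc1cc(OC)cc(O)c1C(=O)O | target

**Step count and risks**

Total step count: 10. Longest linear sequence: 9 steps (steps 1–6 and 8–10 from compound 1); step 7 is a one-step side branch.

Steps most likely to fail:

1. Step 4. The aryl anion may be protonated before it reaches the weakly electrophilic ester carbonyl, giving arylation without acyl transfer, or the product may be arylated a second time at its benzylic CH2. The fallback sets out from 7 and comes back at 9, and builds the homophthalate without an aryne. Arylation of 7 with commercial 1-bromo-3,5-dimethoxybenzene (COc1cc(Br)cc(OC)c1) under Pd(dba)2/P(t-Bu)3 catalysis with K3PO4 in toluene at 70 °C should give dimethyl 2-(3,5-dimethoxyphenyl)malonate F1. Krapcho demethoxycarbonylation (LiCl, wet DMSO, 150 °C) should give methyl 2-(3,5-dimethoxyphenyl)acetate F2. Vilsmeier–Haack formylation (POCl3, DMF), which should go ortho to the side chain and para to a methoxy group, gives methyl 2-(2-formyl-3,5-dimethoxyphenyl)acetate F3. Pinnick oxidation (NaClO2, NaH2PO4, 2-methyl-2-butene, t-BuOH/H2O) gives 2,4-dimethoxy-6-(2-methoxy-2-oxoethyl)benzoic acid F4, and methylation with iodomethane and K2CO3 in DMF gives 9.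

2. Step 10. Hydroxide attack on the hindered, phenoxide-deactivated ester may be slow enough that intramolecular C-acylation of the ketone enolate (Claisen-type closure to a naphthalenediol) competes, and the acid may lactonise or decarboxylate on acidification. The fallback sets out from 18 and comes back at 19, and replaces ester hydrolysis by lactone opening. Heating 18 with catalytic p-toluenesulfonic acid in toluene with removal of methanol should close the enol lactone 8-hydroxy-6-methoxy-3-undecyl-1H-isochromen-1-one F5. This isocoumarin is far more electrophilic than the methyl ester and should be opened by KOH in aqueous EtOH at rt to 40 °C directly to the carboxylate, which can no longer undergo acyl transfer. Cold acidification gives 19.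

3. Step 1. Bromination may show poor positional selectivity, with attack para to the hydroxyl or a second bromination, and the isomers may be hard to separate. The fallback sets out from 1 and comes back at 6, and fixes the position by directed ortho-metalation. Carbamoylation of 1 (ClC(O)NEt2, K2CO3, MeCN, reflux) gives 3,5-dimethoxyphenyl N,N-diethylcarbamate F6. Lithiation with s-BuLi/TMEDA in THF at −78 °C should occur at the carbon shared by the carbamate and a methoxy group, and quenching with Me3SiCl at that temperature gives 3,5-dimethoxy-2-(trimethylsilyl)phenyl N,N-diethylcarbamate F7. Reductive removal of the carbamate with LiAlH4 in THF gives 3,5-dimethoxy-2-(trimethylsilyl)phenol F8, and Tf2O with pyridine in CH2Cl2 at 0 °C gives 6.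

**Further compounds**

F1 | step 4 | dimethyl 2-(3,5-dimethoxyphenyl)malonate | COC(=O)C(C(=O)OC)c1cc(OC)cc(OC)c1
F2 | step 4 | methyl 2-(3,5-dimethoxyphenyl)acetate | COC(=O)Cc1cc(OC)cc(OC)c1
F3 | step 4 | methyl 2-(2-formyl-3,5-dimethoxyphenyl)acetate | COC(=O)Cc1cc(OC)cc(OC)c1C=O
F4 | step 4 | 2,4-dimethoxy-6-(2-methoxy-2-oxoethyl)benzoic acid | COC(=O)Cc1cc(OC)cc(OC)c1C(=O)O
F5 | step 10 | 8-hydroxy-6-methoxy-3-undecyl-1H-isochromen-1-one | CCCCCCCCCCCC1=Cc2cc(OC)cc(O)c2C(=O)O1
F6 | step 1 | 3,5-dimethoxyphenyl N,N-diethylcarbamate | CCN(CC)C(=O)Oc1cc(OC)cc(OC)c1
F7 | step 1 | 3,5-dimethoxy-2-(trimethylsilyl)phenyl N,N-diethylcarbamate | CCN(CC)C(=O)Oc1cc(OC)cc(OC)c1[Si](C)(C)C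
F8 | step 1 | 3,5-dimethoxy-2-(trimethylsilyl)phenol | COc1cc(O)c([Si](C)(C)C)c(OC)c1
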